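All runs were generated by integration with made-up constants, and the scatter is random.

A rate proportional to the substrate left, with one fixed constant of proportion, cannot climb while that substrate falls, yet in the midnight run, a closed flask of substrate and catalyst, the rate per unit of substrate left reads 0.0527 min⁻¹ over the first 1.0 min and 0.213 min⁻¹ between 4.0 min and 6.4 min, higher than before.

| flask | substrate | catalyst | time |
|---|---|---|---|
| summer | 0.150 M | 0.00750 M |  |
| spring | 0.0600 M | 0.00750 M |  |
| midnight | 0.220 M | 0.00750 M |  |
| noon | 0.150 M | 0.0110 M |  |
| autumn | 0.450 M | 0.00750 M | 6.4 min |

- summer run (time / min: [target] / M): 0.26: 0.0015; 0.41: 0.0029; 0.64: 0.0041; 1.0: 0.0088; 1.6: 0.0147; 2.6: 0.0249; 4.0: 0.0418; 6.4: 0.0744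
- spring run (time / min: [target] / M): 0.26: 0.0020; 0.41: 0.0015; 0.64: 0.0017; 1.0: 0.0040; 1.6: 0.0055; 2.6: 0.0084; 4.0: 0.0125; 6.4: 0.0206
- midnight run (time / min: [target] / M): 0.26: 0.0030; 0.41: 0.0031; 0.64: 0.0061; 1.0: 0.0113; 1.6: 0.0220; 2.6: 0.0401; 4.0: 0.0730; 6.4: 0.1328
- noon run (time / min: [target] / M): 0.26: 0.0026; 0.41: 0.0027; 0.64: 0.0052; 1.0: 0.0095; 1.6: 0.0160; 2.6: 0.0289; 4.0: 0.0505; 6.4: 0.0840

(standard deviation of a reading: 8 × 10⁻⁴ M)

- Overall: substrate -> target, with catalyst as catalyst.
- Constant volume, constant temperature.
- A reading of a species includes what of it is bound.
- An order is taken over about fifteen percent of the charge, up and down.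

- the power of [substrate] that the first rate follows, about the charge of the summer run; measure it at two percent of substrate made into target (one fixed amount of target, the same in the runs compared)
- the power of [catalyst] that the first rate follows, about the charge of the summer run; measure it at two percent of substrate made into target
- the spring run starts with 0.0900 M less of substrate than the summer run, and with no target. Compared where both hold the same amount of substrate, once fifteen percent of what the spring run was charged with has turned into target, is the spring run faster, slower or alike (within a tenth)?
- target in the autumn run at 6.4 min, as a share of the substrate charged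

We read that climb as the work of target. Divided by the target gained between the two windows, it gives 1.65 L mol⁻¹ min⁻¹, which we call the gain, the rate per unit of substrate left that each mole per litre of target adds. Taking the gain away leaves a base term, which reads 0.0434 min⁻¹ in the midnight run and 0.0555 min⁻¹ in the spring run.

Let x be the fraction of the charge turned into target. Per minute, the fraction left then shrinks, per unit of itself, by the base term plus the gain times the charge times x, a logistic law. For the autumn run, gain times charge is 0.741 min⁻¹.

Now the bracket for the autumn run at 6.4 min. From above, the charge caps the share at 100 %. From below, the smaller base term without any gain gives 24.3 %. Integrating the law tightens this to 89.3 % with the smaller base term and 91.9 % with the larger, the scatter in the gain aside.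

The summer run holds 0.0900 M more target than the spring run at equal substrate. With 0.00900 M of target in the spring run, we reckon the spring rate over the summer rate at 0.282 to 0.322, so slower.

The forecast gives orders of 1 in substrate and 0.45 in catalyst, slower for the spring run, and 86 % for the autumn run, below our bracket, with the remark “Target there goes beyond the tested range, where saturation could occur”.

The simulation gives orders of 0.96 and 0.54, slower for the spring run, and 90.5 % for the autumn run, inside our bracket.

    catalyst + substrate ⇌ catalyst-substrate complex (29.34 L mol⁻¹ min⁻¹, 1.428 min⁻¹)
    catalyst-substrate complex → target + catalyst (11.70 min⁻¹)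
    substrate + target → 2 target (1.686 L mol⁻¹ min⁻¹)
    2 catalyst ⇌ resting dimer, settled at all times (662.0 L mol⁻¹)

In the autumn run, gain times charge, 0.741 min⁻¹, far exceeds the base term, and with the step from substrate and target to two target taken away, that run gives 25.5 % instead of 90.5 %. The same gain carries to the spring run against the summer run at equal substrate, where it gave us 0.282 to 0.322. The simulated ratio there is 0.31, and without that step it is 1.0.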